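Amounts first: you charge 3.0 M of substrate against 6.0 mM of catalyst and 9.2 mM of added ligand, and you want to know how much stands as target after 40 min.

substrate 3.0 M; gas phase 200 mM (held); catalyst 6.0 mM; added ligand 9.2 mM; time 40 min

    gas phase ⇌ dissolved gas, rate k1*(csat - [dissolved gas]) (k1 = 0.10 s⁻¹, csat = 200 mM)
    substrate + dissolved gas + catalyst → catalyst + target (k2 = 0.61 M⁻² s⁻¹)
    catalyst + added ligand ⇌ idle complex (K3 = 1900 M⁻¹, k3 = 0.58 M⁻¹ s⁻¹)
    substrate + target → side product (k4 = 3.6 × 10⁻⁴ M⁻¹ s⁻¹)

- in percentages every species weighs as the substrate in it: one side product counts as two
- at the start none of the gas is dissolved
- run time (flask): 40 min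

- alpha: doubling the transfer coefficient of step 1, all else as stated
- gamma: doubling the amount of catalyst, all else as stated
- delta: doubling the saturation concentration of gas phase, all else as stated

* the target standing at 40 min, as a percentage of the substrate charged
* concentration of dissolved gas in solution at 10 min, in percent of saturation
* the change that raises the amount of target at 40 min, in percent of the substrate charged most ("none" if none brings more than 2 percentage points) (alpha / gamma / delta / none)
* amount of target at 40 min, in percent of the substrate charged, after delta

Turn the question round: what would these numbers have to show for a high yield? The catalytic step makes target at 0.61 M⁻² s⁻¹·c(substrate)·c(dissolved gas)·c(catalyst), and the side step eats it at 3.6 × 10⁻⁴ M⁻¹ s⁻¹·c(substrate)·c(target). So c(substrate) cancels, the two balance at a single c(target), and I hold that balance against the substrate charged.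

Here is my reckoning for this flask. The added ligand binds within about 3.12 min, shorter than the run, so I take binding at equilibrium, which leaves 0.712 mM of free catalyst. Transfer at 0.10 s⁻¹ is much faster than that catalyst's uptake of gas, 0.00130 s⁻¹, so I set c(dissolved gas) at 200 mM, about 98.7% of saturation. The balance, 0.241 M, is what I call the balance level of target: the making constant times saturated dissolved gas times free catalyst at equilibrium, over the eating constant.

That is 8.04% of the charge, or −1.10 in powers of ten, so this flask stands about one power short of a high yield. Target's half-life of 11 min under the side step is short against the run, so I commit to y near the balance level. Delta doubles the balance level to 16.1%. Alpha leaves it alone. Gamma frees 3.90 mM of catalyst and lifts the balance level to 44.0%, so gamma is my choice.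

The forecast gives y 9.2%, sat 98.3%, best gamma and yb 19%, on the ground that “Doubling catalyst overwhelms the ligand”. Its y and yb lie above mine and its sat below; its choice is mine.

The flask gives y 9.23%, sat 98.3%, best gamma and yb 18.9%, with gains of 24 percentage points for gamma, 9.7 points for delta and 0.15 points for alpha. At 40.0 min target is made at 0.866 of the rate it is eaten. The balance level is no upper bound: target stands higher than it, the level over the standing target gives 0.871, and after 400 min target stands at 8.07%.

In the neighbour flask with 1.8 M of substrate the balance level keeps its 0.241 M, which is 13.4% of that smaller charge. That neighbour flask gives 13.7%.

The constants used here come from no measurement; the result is computed.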